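(Readings and results are calculated with made-up constants, noise included.)

Monomer in chains divided by chains begun is the length asked for, the number-average chain length, so two tallies are needed: how much free monomer has entered chains, and how many chains have begun. The earlier runs show the first tally and not the second.

the same everywhere: pre-initiator 10 mol%

| charge | free monomer | remark | time |
|---|---|---|---|
| autumn | 0.093 M | run made earlier |  |
| spring | 0.42 M | run made earlier |  |
| Saturday's | 0.16 M |  | 2.0 min |
| Sunday's | 0.60 M |  | 2.0 min |

| run | time / s | monomer in chains / % |
|---|---|---|
| autumn | 15.0 | 0 |
| autumn | 30.0 | 2.5 |
| autumn | 50.0 | 6.0 |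
| autumn | 60.0 | 11.0 |
| autumn | 80.0 | 19.0 |
| autumn | 90.0 | 22.9 |
| autumn | 120 | 37.1 |
| spring | 10.0 | 1.6 |
| spring | 20.0 | 6.4 |
| spring | 30.0 | 16.5 |
| spring | 50.0 | 42.2 |
| spring | 80.0 | 74.8 |
| spring | 90.0 | 82.0 |
| spring | 120 | 94.4 |

(each reading ± 1 percentage point)

* which of the two ends with the longer chains by the average number of monomer units in a chain (chains begun, living or dead) ("neither" if they lie within 10%) (Saturday's / Sunday's / neither)
* average number of monomer units in a chain (chains begun, living or dead) at the end, Saturday's
* average number of monomer units in a chain (chains begun, living or dead) at the end, Sunday's

- the average divides the monomer in chains by the number of chains begun, living and dead together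
- the earlier runs do not show the number of chains; that part of a forecast is a guess

The rate starts near nothing. In the early readings of both runs the rate per free monomer climbs in step with time, so the logarithm L grows as the time squared:

L = −ln(fraction of free monomer left)

Autumn reads 0.464 at 120 s, and spring reads 0.548 at 50.0 s, which the square of the times carries to 3.16 at 2.0 min. Between these two readings L goes as the charge to the power 1.27, which scales it to 0.925 for Saturday's and 4.97 for Sunday's.

The slowing is the falling fraction of free monomer, which multiplies the rate. Accumulated over 2.0 min, it leaves these fractions:

Saturday's: 39.7% left, 60.3% reacted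
Sunday's: 0.694% left, 99.3% reacted

Counting one chain per pre-initiator, the whole charge begun gives the fraction reacted over the loading:

Saturday's: 6.03
Sunday's: 9.93

This is the floor length, the length with the whole pre-initiator charge begun as chains. The share begun stays unknown, but with like shares Sunday's ends longer, by a factor of 1.65.

The forecast also names Sunday's, at 20 (8 to 50) and 28 (11 to 70), and says of its share: “This fraction is a guess”.

Saturday's ends at 11.0 and Sunday's at 19.3, so Sunday's is longer, with 28% and 28% of the pre-initiator left in them. These lengths stand at 1.82 and 1.94 times their floors, which puts the share of the charge begun at 54.8% and 51.5%.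

    free monomer + initiator → living end + monomer in chains (k = 0.256 /M/s)
    free monomer + living end → monomer in chains + living end, rate k2*[living end]*[free monomer] (k = 1.57 /M/s)
    pre-initiator → initiator (k = 0.0106 /s)

Saturday's flask left until 5.0 min has a floor length of 9.97. It gives 13.6, so 73.3% of the charge has begun.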